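**Retrosynthetic overview**
1. The four benzyl ethers come off last. Before that, ring C (the pyranone: O1–C2, C3–C4, C4–C4a) is closed in one operation from an o-iodophenol, CO and 3,4-bis(benzyloxy)phenylacetylene by Pd carbonylative alkynylation and oxa-Michael closure.
2. Feature used: in ring A the ring oxygen O1 (on C8a) lies para to C6, the carbon carrying the cyclohexylmethyl group. The 4-alkyl-3,5-bis(benzyloxy)phenol therefore has two equivalent ortho positions, one iodine defines C4a, and only the 6-substituted chromenone can form, never the 8-substituted one.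
3. The tertiary carbinol C2′ of the cyclohexane comes from an exocyclic methylene group (epoxidation anti to the axial C6′ methyl, then hydride opening). The benzylic hydroxyl left by the C–C coupling is removed by radical deoxygenation.
4. The aryl–CH bond and the C1′ stereocentre are made together by Brown allylboration of a 2,6-bis(benzyloxy)-4-silyloxybenzaldehyde with a (cyclohexenylmethyl)borane derived from 3-methylcyclohexenone.
5. Ring order: the cyclohexane, ring A and ring B are bought; only ring C is built (step 13).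

Key step: step 13

Assumption: C1′, C2′ and C6′ denote the cyclohexane carbons bearing the arylmethyl group, the hydroxyl and the gem-dimethyl group; (−)-Ipc2BOMe is the reagent made from (+)-α-pinene, whose allylboranes add to the Si face of aldehydes.

**Step 1**
Reactants: 1 3,5-bis(benzyloxy)phenol
Product: 2 [3,5-bis(benzyloxy)phenoxy]tri(propan-2-yl)silane
Conditions: TIPSCl, imidazole, DMF, rt
Reagents that add atoms: chlorotri(propan-2-yl)silane, CC(C)[Si](Cl)(C(C)C)C(C)C
Why: Imidazole-promoted O-silylation of the only free hydroxyl installs a phenol protecting group that survives organolithium, radical, peracid and hydride steps and is later removed by fluoride without acid.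

**Step 2**
Reactants: 2 [3,5-bis(benzyloxy)phenoxy]tri(propan-2-yl)silane
Product: 4 2,6-bis(benzyloxy)-4-{[tri(propan-2-yl)silyl]oxy}benzaldehyde, via aryllithium 3 (not isolated)
Conditions: n-BuLi, TMEDA, THF, 0 °C; DMF, −78 °C → rt
Reagents that add atoms: N,N-dimethylformamide, CN(C)C=O
Why: Directed ortho-metalation should occur at the position flanked by both benzyloxy groups (the bulky silyloxy group does not direct), and the aryllithium is formylated by DMF.

**Step 3**
Reactants: 5 3-methylcyclohex-2-en-1-one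
Product: 7 3,3-dimethylcyclohex-1-en-1-yl trifluoromethanesulfonate, via lithium enolate 6 (not isolated)
Conditions: Me2CuLi (from MeLi, CuI), Et2O, 0 °C; PhNTf2, THF, 0 °C → rt
Reagents that add atoms: lithium dimethylcuprate, [Li+].C[Cu-]C; N-phenylbis(trifluoromethanesulfonimide), O=S(=O)(N(c1ccccc1)S(=O)(=O)C(F)(F)F)C(F)(F)F
Why: Conjugate addition of the Gilman cuprate builds the gem-dimethyl carbon and gives the regiodefined enolate, which is O-triflated in the same flask (conjugate addition–enolate trapping).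

**Step 4**
Reactants: 7 3,3-dimethylcyclohex-1-en-1-yl trifluoromethanesulfonate
Product: 8 1,3,3-trimethylcyclohex-1-ene
Conditions: MeMgBr, Fe(acac)3 (5 mol %), THF/NMP, 0 °C
Reagents that add atoms: methylmagnesium bromide, C[Mg]Br
Why: Iron-catalysed Kumada-type cross-coupling of the alkenyl triflate with the methyl Grignard reagent replaces the triflate by methyl without moving the double bond.

**Step 5**
Reactants: 8 1,3,3-trimethylcyclohex-1-ene; 4 2,6-bis(benzyloxy)-4-{[tri(propan-2-yl)silyl]oxy}benzaldehyde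
Product: 11 (S)-[2,6-bis(benzyloxy)-4-{[tri(propan-2-yl)silyl]oxy}phenyl][(1S)-2,2-dimethyl-6-methylidenecyclohexyl]methanol, via allylpotassium 9 (not isolated), via allylborane 10 (not isolated)
Conditions: 8, n-BuLi, KOt-Bu, THF, −78 → −25 °C; (−)-Ipc2BOMe, −78 °C; BF3·OEt2; 4, −78 °C; NaBO3·4H2O, THF/H2O, rt
Reagents that add atoms: none
Why: Schlosser-base metalation of the allylic methyl group, transfer to boron at the unhindered CH2 terminus and Brown allylboration through a chair Zimmerman–Traxler transition state (aryl group and ring carbon C6′ equatorial, as for an E-crotyl reagent) join the aldehyde carbon to the ring carbon next to the gem-dimethyl group with allylic transposition; Si-face attack dictated by the (+)-α-pinene-derived ligands sets C1′ as S (the carbinol centre, also S, is removed in step 7).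

**Step 6**
Reactants: 11 (S)-[2,6-bis(benzyloxy)-4-{[tri(propan-2-yl)silyl]oxy}phenyl][(1S)-2,2-dimethyl-6-methylidenecyclohexyl]methanol
Product: 12 O-{(S)-[2,6-bis(benzyloxy)-4-{[tri(propan-2-yl)silyl]oxy}phenyl][(1S)-2,2-dimethyl-6-methylidenecyclohexyl]methyl} S-methyl carbonodithioate
Conditions: NaH, imidazole (cat.), CS2, THF, 0 °C; MeI, rt
Reagents that add atoms: carbon disulfide, S=C=S; iodomethane, CI
Why: The sodium alkoxide adds to CS2 and the dithiocarbonate salt is S-methylated (xanthate formation, first half of a Barton–McCombie deoxygenation).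

**Step 7**
Reactants: 12 O-{(S)-[2,6-bis(benzyloxy)-4-{[tri(propan-2-yl)silyl]oxy}phenyl][(1S)-2,2-dimethyl-6-methylidenecyclohexyl]methyl} S-methyl carbonodithioate
Product: 13 {3,5-bis(benzyloxy)-4-{[(1S)-2,2-dimethyl-6-methylidenecyclohexyl]methyl}phenoxy}tri(propan-2-yl)silane
Conditions: Bu3SnH, Et3B (cat.), air, toluene, rt
Reagents that add atoms: none
Why: Barton–McCombie radical deoxygenation (stannyl radical addition to C=S, β-scission to the benzylic radical, H-atom transfer) removes the benzylic oxygen without a benzylic cation, which could lose the C1′ proton, so the C1′ configuration and the exocyclic alkene are kept, and initiation at room temperature avoids Chugaev elimination.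

**Step 8**
Reactants: 13 {3,5-bis(benzyloxy)-4-{[(1S)-2,2-dimethyl-6-methylidenecyclohexyl]methyl}phenoxy}tri(propan-2-yl)silane
Product: 14 {3,5-bis(benzyloxy)-4-{[(3S,4S)-5,5-dimethyl-1-oxaspiro[2.5]octan-4-yl]methyl}phenoxy}tri(propan-2-yl)silane
Conditions: mCPBA, NaHCO3, CH2Cl2, 0 °C
Reagents that add atoms: 3-chloroperoxybenzoic acid, OOC(=O)c1cccc(Cl)c1
Why: Prilezhaev epoxidation of the only alkene; in the chair with the arylmethyl group equatorial the axial approach to the methylene carbon is screened by the syn-axial C6′ methyl, so the peracid should add equatorially and place oxygen trans to the arylmethyl group (substrate control, 3S spiro centre).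

**Step 9**
Reactants: 14 {3,5-bis(benzyloxy)-4-{[(3S,4S)-5,5-dimethyl-1-oxaspiro[2.5]octan-4-yl]methyl}phenoxy}tri(propan-2-yl)silane
Product: 15 (1S,2S)-2-{[2,6-bis(benzyloxy)-4-{[tri(propan-2-yl)silyl]oxy}phenyl]methyl}-1,3,3-trimethylcyclohexan-1-ol
Conditions: LiBHEt3, THF, 0 °C → rt
Reagents that add atoms: none
Why: SN2 hydride opening of the 2,2-disubstituted epoxide at its CH2 carbon by Super-Hydride turns that carbon into the axial methyl group and leaves the tertiary C–O bond, and so the C2′ configuration, untouched.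

**Step 10**
Reactants: 15 (1S,2S)-2-{[2,6-bis(benzyloxy)-4-{[tri(propan-2-yl)silyl]oxy}phenyl]methyl}-1,3,3-trimethylcyclohexan-1-ol
Product: 16 3,5-bis(benzyloxy)-4-{[(1S,2S)-2-hydroxy-2,6,6-trimethylcyclohexyl]methyl}phenol
Conditions: TBAF, THF, 0 °C
Reagents that add atoms: none
Why: Fluoride cleavage of the aryl silyl ether frees the phenol under basic, acid-free conditions that leave the tertiary alcohol and the benzyl ethers alone.

**Step 11**
Reactants: 16 3,5-bis(benzyloxy)-4-{[(1S,2S)-2-hydroxy-2,6,6-trimethylcyclohexyl]methyl}phenol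
Product: 17 3,5-bis(benzyloxy)-4-{[(1S,2S)-2-hydroxy-2,6,6-trimethylcyclohexyl]methyl}-2-iodophenol
Conditions: NIS (1.0 equiv), CH2Cl2, −40 → 0 °C
Reagents that add atoms: N-iodosuccinimide, O=C1CCC(=O)N1I
Why: Electrophilic aromatic iodination ortho to the free phenol; the two ortho positions are equivalent (interchanged by rotation about the aryl–CH2 bond), so one equivalent should give a single mono-iodide.

**Step 12**
Reactants: 18 3,4-bis(benzyloxy)benzaldehyde
Product: 19 1,2-bis(benzyloxy)-4-ethynylbenzene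
Conditions: dimethyl (1-diazo-2-oxopropyl)phosphonate, K2CO3, MeOH, rt
Reagents that add atoms: dimethyl (1-diazo-2-oxopropyl)phosphonate, CC(=O)C(=[N+]=[N-])P(=O)(OC)OC
Why: Seyferth–Gilbert homologation with the Ohira–Bestmann reagent converts the aldehyde into the terminal alkyne under mild base.

**Step 13**
Reactants: 17 3,5-bis(benzyloxy)-4-{[(1S,2S)-2-hydroxy-2,6,6-trimethylcyclohexyl]methyl}-2-iodophenol; 19 1,2-bis(benzyloxy)-4-ethynylbenzene; 20 carbon monoxide
Product: 23 5,7-bis(benzyloxy)-2-[3,4-bis(benzyloxy)phenyl]-6-{[(1S,2S)-2-hydroxy-2,6,6-trimethylcyclohexyl]methyl}-4H-chromen-4-one, via ynone 21 (not isolated), via enaminone 22 (not isolated)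
Conditions: CO (1 atm), PdCl2(PPh3)2 (5 mol %), Et2NH, DMF, 50 °C
Reagents that add atoms: none
Why: Pd(0) adds oxidatively into the C–I bond of 17, CO inserts to give the aroyl–palladium species, and amine-assisted transfer of the alkynyl group of 19 with reductive elimination forms C4a–C4 and C4–C3 in ynone 21 (carbonylative Sonogashira coupling). Diethylamine adds to the ynone to give enaminone 22, and the ortho phenol oxygen displaces the amine by addition–elimination at the β-carbon, forming O1–C2 and closing ring C, the only ring made here, in the 6-endo mode. The closest known reaction type is the palladium-catalysed carbonylative annulation of o-iodophenols with terminal arylacetylenes to flavones in a secondary amine. No stereocentre is created, and the two existing ones are remote and cannot epimerise. The selectivities needed are 6-endo (flavone) over 5-exo (aurone) closure, steered by the enaminone pathway, and 6- over 8-substitution, secured by the single iodine on a phenol whose ortho positions were equivalent. The free tertiary alcohol and the benzyl ethers should be inert in the weakly basic, acid-free medium.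

**Step 14**
Reactants: 23 5,7-bis(benzyloxy)-2-[3,4-bis(benzyloxy)phenyl]-6-{[(1S,2S)-2-hydroxy-2,6,6-trimethylcyclohexyl]methyl}-4H-chromen-4-one
Product: 24 2-(3,4-dihydroxyphenyl)-5,7-dihydroxy-6-{[(1S,2S)-2-hydroxy-2,6,6-trimethylcyclohexyl]methyl}-4H-chromen-4-one
Conditions: H2 (1 atm), 10% Pd/C, THF/MeOH, rt
Reagents that add atoms: none
Why: Hydrogenolysis of the four benzyl ethers under neutral conditions should spare the chromenone C2=C3 bond (a vinylogous ester) and keeps the tertiary alcohol away from acid, which would close a chroman onto the freed 5- or 7-hydroxyl.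

**Compound list**
1 | 3,5-bis(benzyloxy)phenol | Oc1cc(OCc2ccccc2)cc(OCc2ccccc2)c1 | starting material
2 | [3,5-bis(benzyloxy)phenoxy]tri(propan-2-yl)silane | CC(C)[Si](Oc1cc(OCc2ccccc2)cc(OCc2ccccc2)c1)(C(C)C)C(C)C | intermediate
3 | [2,6-bis(benzyloxy)-4-{[tri(propan-2-yl)silyl]oxy}phenyl]lithium | [Li]c1c(OCc2ccccc2)cc(O[Si](C(C)C)(C(C)C)C(C)C)cc1OCc1ccccc1 | intermediate
4 | 2,6-bis(benzyloxy)-4-{[tri(propan-2-yl)silyl]oxy}benzaldehyde | O=Cc1c(OCc2ccccc2)cc(O[Si](C(C)C)(C(C)C)C(C)C)cc1OCc1ccccc1 | intermediate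
5 | 3-methylcyclohex-2-en-1-one | CC1=CC(=O)CCC1 | starting material
6 | lithium 3,3-dimethylcyclohex-1-en-1-olate | [Li+].[O-]C1=CC(C)(C)CCC1 | intermediate
7 | 3,3-dimethylcyclohex-1-en-1-yl trifluoromethanesulfonate | CC1(C)CCCC(OS(=O)(=O)C(F)(F)F)=C1 | intermediate
8 | 1,3,3-trimethylcyclohex-1-ene | CC1=CC(C)(C)CCC1 | intermediate
9 | [(3,3-dimethylcyclohex-1-en-1-yl)methyl]potassium | [K+].[CH2-]C1=CC(C)(C)CCC1 | intermediate
10 | B-[(3,3-dimethylcyclohex-1-en-1-yl)methyl]diisopinocampheylborane (isopinocampheyl groups from (+)-α-pinene) | CC1(C)CCCC(CB([C@@H]2C[C@@H]3C[C@H]([C@H]2C)C3(C)C)[C@@H]2C[C@@H]3C[C@H]([C@H]2C)C3(C)C)=C1 | intermediate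
11 | (S)-[2,6-bis(benzyloxy)-4-{[tri(propan-2-yl)silyl]oxy}phenyl][(1S)-2,2-dimethyl-6-methylidenecyclohexyl]methanol | CC1(C)CCCC(=C)[C@H]1[C@H](O)c1c(OCc2ccccc2)cc(O[Si](C(C)C)(C(C)C)C(C)C)cc1OCc1ccccc1 | intermediate
12 | O-{(S)-[2,6-bis(benzyloxy)-4-{[tri(propan-2-yl)silyl]oxy}phenyl][(1S)-2,2-dimethyl-6-methylidenecyclohexyl]methyl} S-methyl carbonodithioate | CC1(C)CCCC(=C)[C@H]1[C@H](OC(=S)SC)c1c(OCc2ccccc2)cc(O[Si](C(C)C)(C(C)C)C(C)C)cc1OCc1ccccc1 | intermediate
13 | {3,5-bis(benzyloxy)-4-{[(1S)-2,2-dimethyl-6-methylidenecyclohexyl]methyl}phenoxy}tri(propan-2-yl)silane | CC1(C)CCCC(=C)[C@H]1Cc1c(OCc2ccccc2)cc(O[Si](C(C)C)(C(C)C)C(C)C)cc1OCc1ccccc1 | intermediate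
14 | {3,5-bis(benzyloxy)-4-{[(3S,4S)-5,5-dimethyl-1-oxaspiro[2.5]octan-4-yl]methyl}phenoxy}tri(propan-2-yl)silane | CC1(C)CCC[C@@]2(CO2)[C@H]1Cc1c(OCc3ccccc3)cc(O[Si](C(C)C)(C(C)C)C(C)C)cc1OCc1ccccc1 | intermediate
15 | (1S,2S)-2-{[2,6-bis(benzyloxy)-4-{[tri(propan-2-yl)silyl]oxy}phenyl]methyl}-1,3,3-trimethylcyclohexan-1-ol | CC1(C)CCC[C@](C)(O)[C@H]1Cc1c(OCc2ccccc2)cc(O[Si](C(C)C)(C(C)C)C(C)C)cc1OCc1ccccc1 | intermediate
16 | 3,5-bis(benzyloxy)-4-{[(1S,2S)-2-hydroxy-2,6,6-trimethylcyclohexyl]methyl}phenol | CC1(C)CCC[C@](C)(O)[C@H]1Cc1c(OCc2ccccc2)cc(O)cc1OCc1ccccc1 | intermediate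
17 | 3,5-bis(benzyloxy)-4-{[(1S,2S)-2-hydroxy-2,6,6-trimethylcyclohexyl]methyl}-2-iodophenol | CC1(C)CCC[C@](C)(O)[C@H]1Cc1c(OCc2ccccc2)cc(O)c(I)c1OCc1ccccc1 | intermediate
18 | 3,4-bis(benzyloxy)benzaldehyde | O=Cc1ccc(OCc2ccccc2)c(OCc2ccccc2)c1 | starting material
19 | 1,2-bis(benzyloxy)-4-ethynylbenzene | C#Cc1ccc(OCc2ccccc2)c(OCc2ccccc2)c1 | intermediate
20 | carbon monoxide | [C-]#[O+] | starting material
21 | 1-[2,4-bis(benzyloxy)-6-hydroxy-3-{[(1S,2S)-2-hydroxy-2,6,6-trimethylcyclohexyl]methyl}phenyl]-3-[3,4-bis(benzyloxy)phenyl]prop-2-yn-1-one | CC1(C)CCC[C@](C)(O)[C@H]1Cc1c(OCc2ccccc2)cc(O)c(C(=O)C#Cc2ccc(OCc3ccccc3)c(OCc3ccccc3)c2)c1OCc1ccccc1 | intermediate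
22 | 1-[2,4-bis(benzyloxy)-6-hydroxy-3-{[(1S,2S)-2-hydroxy-2,6,6-trimethylcyclohexyl]methyl}phenyl]-3-[3,4-bis(benzyloxy)phenyl]-3-(diethylamino)prop-2-en-1-one (alkene geometry not fixed) | CC1(C)CCC[C@](C)(O)[C@H]1Cc1c(OCc2ccccc2)cc(O)c(C(=O)C=C(N(CC)CC)c2ccc(OCc3ccccc3)c(OCc3ccccc3)c2)c1OCc1ccccc1 | intermediate
23 | 5,7-bis(benzyloxy)-2-[3,4-bis(benzyloxy)phenyl]-6-{[(1S,2S)-2-hydroxy-2,6,6-trimethylcyclohexyl]methyl}-4H-chromen-4-one | CC1(C)CCC[C@](C)(O)[C@H]1Cc1c(OCc2ccccc2)cc2oc(-c3ccc(OCc4ccccc4)c(OCc4ccccc4)c3)cc(=O)c2c1OCc1ccccc1 | intermediate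
24 | 2-(3,4-dihydroxyphenyl)-5,7-dihydroxy-6-{[(1S,2S)-2-hydroxy-2,6,6-trimethylcyclohexyl]methyl}-4H-chromen-4-one | CC1(C)CCC[C@](C)(O)[C@H]1Cc1c(O)cc2oc(-c3ccc(O)c(O)c3)cc(=O)c2c1O | target

**Totals**
Total step count: 14. Longest linear sequence: 11 steps (5 → 7 → 8 → 11 → 12 → 13 → 14 → 15 → 16 → 17 → 23 → 24).

**Steps most likely to fail**

Step 5. The allyl transfer from the hindered borane 10 to the di-ortho-substituted, electron-rich aldehyde 4 may be slow and may lose reagent control of the aldehyde face. The fallback sets out from 8 and 2 and returns at 13. Borane 10 is added instead to ethyl glyoxylate, a small and reactive aldehyde, to give ethyl (2S)-2-[(1S)-2,2-dimethyl-6-methylidenecyclohexyl]-2-hydroxyacetate F1. LiAlH4 reduction gives (1S)-1-[(1S)-2,2-dimethyl-6-methylidenecyclohexyl]ethane-1,2-diol F2, and NaIO4 cleavage gives (1S)-2,2-dimethyl-6-methylidenecyclohexane-1-carbaldehyde F3, which is used at once. Aryllithium 3, made from 2 as in step 2 but without formylation, adds to F3 at −78 °C to give 11 together with its carbinol epimer (R)-[2,6-bis(benzyloxy)-4-{[tri(propan-2-yl)silyl]oxy}phenyl][(1S)-2,2-dimethyl-6-methylidenecyclohexyl]methanol F4. The mixture is taken through the conditions of steps 6 and 7, the epimer passing through its xanthate O-{(R)-[2,6-bis(benzyloxy)-4-{[tri(propan-2-yl)silyl]oxy}phenyl][(1S)-2,2-dimethyl-6-methylidenecyclohexyl]methyl} S-methyl carbonodithioate F5, and both epimers converge on 13.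

Step 8. The peracid may attack both faces of the exocyclic alkene, because the ring can also react through the chair with an axial arylmethyl group, and it may oxidise the electron-rich arene. The fallback sets out from 13 and returns at 14. Upjohn dihydroxylation (OsO4 cat., NMO, acetone/H2O) uses a bulkier oxidant that should discriminate more strongly against the face screened by the axial C6′ methyl and does not touch the arene; it gives (1S,2S)-2-{[2,6-bis(benzyloxy)-4-{[tri(propan-2-yl)silyl]oxy}phenyl]methyl}-1-(hydroxymethyl)-3,3-dimethylcyclohexan-1-ol F6. Selective tosylation of the primary hydroxyl (TsCl, pyridine) gives [(1S,2S)-2-{[2,6-bis(benzyloxy)-4-{[tri(propan-2-yl)silyl]oxy}phenyl]methyl}-1-hydroxy-3,3-dimethylcyclohexyl]methyl 4-methylbenzenesulfonate F7. NaH in THF then closes F7 to epoxide 14 with the tertiary C–O bond intact.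

Step 13. CO insertion and alkynyl transfer at the doubly ortho-substituted aroyl–palladium centre may be slow, which would divert material to aminocarbonylation by diethylamine, to non-carbonylative coupling and benzofuran formation, or to 5-exo closure. The fallback sets out from 17 and 19 and returns at 23. Compound 17 is O-allylated (allyl bromide, K2CO3, acetone) to (1S,2S)-2-{[2,6-bis(benzyloxy)-3-iodo-4-(prop-2-en-1-yloxy)phenyl]methyl}-1,3,3-trimethylcyclohexan-1-ol F8. Alkyne 19 is deprotonated (n-BuLi) and acylated with N-methoxy-N-methylcarbamoyl chloride to 3-[3,4-bis(benzyloxy)phenyl]-N-methoxy-N-methylprop-2-ynamide F9. Iodine–lithium exchange on F8 (t-BuLi, 3 equiv, the first consumed by the tertiary alcohol, THF, −78 °C) and addition to F9 gives 1-[2,4-bis(benzyloxy)-3-{[(1S,2S)-2-hydroxy-2,6,6-trimethylcyclohexyl]methyl}-6-(prop-2-en-1-yloxy)phenyl]-3-[3,4-bis(benzyloxy)phenyl]prop-2-yn-1-one F10. Pd(PPh3)4 with morpholine removes the allyl group, and the liberated ynone 21 should cyclise under the same secondary amine, through the corresponding enaminone, to 23.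

**Further compounds**
F1 | step 5 | ethyl (2S)-2-[(1S)-2,2-dimethyl-6-methylidenecyclohexyl]-2-hydroxyacetate | CC1(C)CCCC(=C)[C@H]1[C@H](O)C(=O)OCC
F2 | step 5 | (1S)-1-[(1S)-2,2-dimethyl-6-methylidenecyclohexyl]ethane-1,2-diol | CC1(C)CCCC(=C)[C@H]1[C@H](O)CO
F3 | step 5 | (1S)-2,2-dimethyl-6-methylidenecyclohexane-1-carbaldehyde | CC1(C)CCCC(=C)[C@H]1C=O
F4 | step 5 | (R)-[2,6-bis(benzyloxy)-4-{[tri(propan-2-yl)silyl]oxy}phenyl][(1S)-2,2-dimethyl-6-methylidenecyclohexyl]methanol | CC1(C)CCCC(=C)[C@H]1[C@@H](O)c1c(OCc2ccccc2)cc(O[Si](C(C)C)(C(C)C)C(C)C)cc1OCc1ccccc1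
F5 | step 5 | O-{(R)-[2,6-bis(benzyloxy)-4-{[tri(propan-2-yl)silyl]oxy}phenyl][(1S)-2,2-dimethyl-6-methylidenecyclohexyl]methyl} S-methyl carbonodithioate | CC1(C)CCCC(=C)[C@H]1[C@@H](OC(=S)SC)c1c(OCc2ccccc2)cc(O[Si](C(C)C)(C(C)C)C(C)C)cc1OCc1ccccc1
F6 | step 8 | (1S,2S)-2-{[2,6-bis(benzyloxy)-4-{[tri(propan-2-yl)silyl]oxy}phenyl]methyl}-1-(hydroxymethyl)-3,3-dimethylcyclohexan-1-ol | CC1(C)CCC[C@](CO)(O)[C@H]1Cc1c(OCc2ccccc2)cc(O[Si](C(C)C)(C(C)C)C(C)C)cc1OCc1ccccc1
F7 | step 8 | [(1S,2S)-2-{[2,6-bis(benzyloxy)-4-{[tri(propan-2-yl)silyl]oxy}phenyl]methyl}-1-hydroxy-3,3-dimethylcyclohexyl]methyl 4-methylbenzenesulfonate | CC1(C)CCC[C@](COS(=O)(=O)c2ccc(C)cc2)(O)[C@H]1Cc1c(OCc2ccccc2)cc(O[Si](C(C)C)(C(C)C)C(C)C)cc1OCc1ccccc1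
F8 | step 13 | (1S,2S)-2-{[2,6-bis(benzyloxy)-3-iodo-4-(prop-2-en-1-yloxy)phenyl]methyl}-1,3,3-trimethylcyclohexan-1-ol | CC1(C)CCC[C@](C)(O)[C@H]1Cc1c(OCc2ccccc2)cc(OCC=C)c(I)c1OCc1ccccc1
F9 | step 13 | 3-[3,4-bis(benzyloxy)phenyl]-N-methoxy-N-methylprop-2-ynamide | CON(C)C(=O)C#Cc1ccc(OCc2ccccc2)c(OCc2ccccc2)c1
F10 | step 13 | 1-[2,4-bis(benzyloxy)-3-{[(1S,2S)-2-hydroxy-2,6,6-trimethylcyclohexyl]methyl}-6-(prop-2-en-1-yloxy)phenyl]-3-[3,4-bis(benzyloxy)phenyl]prop-2-yn-1-one | CC1(C)CCC[C@](C)(O)[C@H]1Cc1c(OCc2ccccc2)cc(OCC=C)c(C(=O)C#Cc2ccc(OCc3ccccc3)c(OCc3ccccc3)c2)c1OCc1ccccc1
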